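**Retrosynthetic overview**
- Agehoustin C comes from its 3'-O-benzyl ether by hydrogenolysis in the last step; the 3'-OH is carried as OBn from 2,6-dimethoxyphenol.
- The C2–C1' bond is cut into 5,6,7,8-tetramethoxychromone (rings A and C) and 3-(benzyloxy)-2,4,5-trimethoxybenzoic acid (ring B); they are joined by a decarboxylative dehydrogenative Heck arylation, the proposed new step.
- The chromone comes from 2'-hydroxy-3',4',5',6'-tetramethoxyacetophenone (enaminone cyclisation), made from 2,3,4,5-tetramethoxyphenol, made from 1,2,3,4-tetramethoxybenzene by lithiation–borylation–oxidation.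
- The ring B acid comes from the bromo acid (Ullmann methoxylation), made from a symmetric dibromide (mono Br/Li exchange, CO2), made from the benzyl ether of 2,6-dimethoxyphenol.
- Ring order: rings A and B are bought as benzenes; ring C is the only ring built (on ring A); ring B is attached last.

Assumption: the target SMILES holds no stereocentre, stereogenic double bond or axis, so Agehoustin C is achiral and the route only has to deliver the drawn constitution.

**Route**

Step 1
Reactants: 1 1,2,3,4-tetramethoxybenzene
Product: 4 2,3,4,5-tetramethoxyphenol, via aryllithium 2 (not isolated), via lithium arylborate 3 (not isolated)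
Conditions: n-BuLi, TMEDA, THF, 0 °C to rt; B(OMe)3, −78 °C to rt; then AcOH, 30% H2O2, 0 °C to rt
Reagents that add atoms: hydrogen peroxide OO (phenol oxygen of 4); n-butyllithium [Li]CCCC (lithium of 2 and 3); trimethyl borate COB(OC)OC (boron and methoxy groups of 3)
Why: Methoxy-directed ortho-lithiation (directed ortho-metalation) of the symmetric arene can give only one aryllithium because both free positions are equivalent, and borylation followed by peroxide oxidation (1,2-aryl shift from boron to oxygen) is a standard arene-to-phenol sequence; no stereocentre is formed.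

Step 2
Reactants: 4 2,3,4,5-tetramethoxyphenol
Product: 5 1-(2-hydroxy-3,4,5,6-tetramethoxyphenyl)ethan-1-one
Conditions: AcOH (2 equiv), BF3·OEt2 (solvent), 85 °C; aq NaOAc work-up
Reagents that add atoms: acetic acid CC(=O)O
Why: Friedel–Crafts (Nencki-type) C-acylation of the very electron-rich phenol can only go to C6, the single unsubstituted ring carbon, which is ortho to the OH, and the hydrogen-bonded ortho-hydroxy ketone resists further acylation.

Step 3
Reactants: 5 1-(2-hydroxy-3,4,5,6-tetramethoxyphenyl)ethan-1-one
Product: 7 5,6,7,8-tetramethoxy-4H-chromen-4-one, via enaminone 6 (not isolated)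
Conditions: Me2NCH(OMe)2, toluene, 100 °C; then conc. HCl, CH2Cl2, rt
Reagents that add atoms: N,N-dimethylformamide dimethyl acetal COC(OC)N(C)C
Why: Condensation of the methyl ketone with the amide acetal gives the enaminone, and acid-promoted intramolecular conjugate addition of the phenol with loss of dimethylamine (enaminone route to chromones) closes ring C without touching the methyl ethers.

Step 4
Reactants: 8 2,6-dimethoxyphenol
Product: 9 2-(benzyloxy)-1,3-dimethoxybenzene
Conditions: BnBr, K2CO3, DMF, 60 °C
Reagents that add atoms: benzyl bromide BrCc1ccccc1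
Why: Williamson etherification of the phenol installs a benzyl group that survives organolithium, alkoxide and oxidative palladium/silver conditions and is removed by hydrogenolysis at the end.

Step 5
Reactants: 9 2-(benzyloxy)-1,3-dimethoxybenzene
Product: 10 3-(benzyloxy)-1,5-dibromo-2,4-dimethoxybenzene
Conditions: NBS (2.1 equiv), MeCN, 0 °C to rt, dark
Reagents that add atoms: N-bromosuccinimide O=C1CCC(=O)N1Br
Why: Electrophilic aromatic bromination is directed by each methoxy group to the two equivalent positions that are ortho to one OMe and para to the other (C4 and C6 of 9), while C5, meta to both, stays untouched, so the symmetric dibromide is the expected product.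

Step 6
Reactants: 10 3-(benzyloxy)-1,5-dibromo-2,4-dimethoxybenzene
Product: 12 3-(benzyloxy)-5-bromo-2,4-dimethoxybenzoic acid, via aryllithium 11 (not isolated)
Conditions: n-BuLi (1.0 equiv), THF, −78 °C; CO2 (g), −78 °C to rt; then aq HCl
Reagents that add atoms: carbon dioxide O=C=O; n-butyllithium [Li]CCCC (lithium of 11)
Why: Bromine–lithium exchange with one equivalent of n-BuLi at −78 °C is faster than any proton transfer and the two bromines are equivalent, so one defined aryllithium forms and is carboxylated by CO2 to the benzoic acid.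

Step 7
Reactants: 12 3-(benzyloxy)-5-bromo-2,4-dimethoxybenzoic acid
Product: 13 3-(benzyloxy)-2,4,5-trimethoxybenzoic acid
Conditions: NaOMe (5 equiv), CuBr (20 mol%), DMF/MeOH, 110 °C; then aq HCl
Reagents that add atoms: sodium methoxide [Na+].[O-]C
Why: Ullmann-type CuBr-catalysed methoxylation of the aryl bromide (copper-mediated C–O coupling) runs on the carboxylate salt, which shields the acid function from NaOMe, and the benzyl ether is inert to alkoxide.

Step 8
Reactants: 7 5,6,7,8-tetramethoxy-4H-chromen-4-one; 13 3-(benzyloxy)-2,4,5-trimethoxybenzoic acid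
Product: 14 2-[3-(benzyloxy)-2,4,5-trimethoxyphenyl]-5,6,7,8-tetramethoxy-4H-chromen-4-one
Conditions: 13 (1.5 equiv), Pd(O2CCF3)2 (20 mol%), Ag2CO3 (3 equiv), DMSO/DMF (1:20), 120 °C
Reagents that add atoms: none
Why: Proposed new method: decarboxylative dehydrogenative Heck arylation of a chromone C2–H bond by an ortho-methoxybenzoic acid, which to my knowledge has not been shown for chromones; the carboxylate of 13, twisted out of plane by its ortho-methoxy group, loses CO2 at divalent palladium (silver-assisted) to give an electron-rich aryl–palladium trifluoroacetate, this adds across C2=C3 of 7 with the aryl group on C2 (the β-carbon of the enone and the oxygen-bearing carbon of the enol ether, so both polarisations agree), the C3–palladium enolate epimerises through its oxygen-bound form and syn β-hydride elimination of H-2 delivers the flavone, and Ag2CO3 takes up the two protons and returns zerovalent palladium to divalent palladium; the closest known reaction types are the decarboxylative Heck olefination of ortho-alkoxybenzoic acids with acrylates, styrenes and cyclic enones and the oxidative Heck C2-arylation of chromones with arylboronic acids; no stereocentre is formed.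

Step 9
Reactants: 14 2-[3-(benzyloxy)-2,4,5-trimethoxyphenyl]-5,6,7,8-tetramethoxy-4H-chromen-4-one
Product: 15 Agehoustin C
Conditions: H2 (1 atm), 10% Pd/C, EtOAc/MeOH, rt
Reagents that add atoms: none
Why: Hydrogenolysis of the aryl benzyl ether over Pd/C at 1 atm and room temperature is chemoselective because the C2=C3 bond of the flavone is part of a vinylogous ester in an aromatic pyranone and is not reduced under these mild conditions, and the seven methyl ethers are inert.

**Compound list**

1 | 1,2,3,4-tetramethoxybenzene | COc1ccc(OC)c(OC)c1OC | starting material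
2 | (2,3,4,5-tetramethoxyphenyl)lithium | [Li]c1cc(OC)c(OC)c(OC)c1OC | intermediate
3 | lithium trimethoxy(2,3,4,5-tetramethoxyphenyl)borate | [Li+].CO[B-](OC)(OC)c1cc(OC)c(OC)c(OC)c1OC | intermediate
4 | 2,3,4,5-tetramethoxyphenol | COc1cc(O)c(OC)c(OC)c1OC | intermediate
5 | 1-(2-hydroxy-3,4,5,6-tetramethoxyphenyl)ethan-1-one | CC(=O)c1c(O)c(OC)c(OC)c(OC)c1OC | intermediate
6 | (E)-3-(dimethylamino)-1-(2-hydroxy-3,4,5,6-tetramethoxyphenyl)prop-2-en-1-one | CN(C)/C=C/C(=O)c1c(O)c(OC)c(OC)c(OC)c1OC | intermediate
7 | 5,6,7,8-tetramethoxy-4H-chromen-4-one | O=c1ccoc2c(OC)c(OC)c(OC)c(OC)c12 | intermediate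
8 | 2,6-dimethoxyphenol | COc1cccc(OC)c1O | starting material
9 | 2-(benzyloxy)-1,3-dimethoxybenzene | COc1cccc(OC)c1OCc2ccccc2 | intermediate
10 | 3-(benzyloxy)-1,5-dibromo-2,4-dimethoxybenzene | COc1c(Br)cc(Br)c(OC)c1OCc2ccccc2 | intermediate
11 | [3-(benzyloxy)-5-bromo-2,4-dimethoxyphenyl]lithium | [Li]c1cc(Br)c(OC)c(OCc2ccccc2)c1OC | intermediate
12 | 3-(benzyloxy)-5-bromo-2,4-dimethoxybenzoic acid | OC(=O)c1cc(Br)c(OC)c(OCc2ccccc2)c1OC | intermediate
13 | 3-(benzyloxy)-2,4,5-trimethoxybenzoic acid | OC(=O)c1cc(OC)c(OC)c(OCc2ccccc2)c1OC | intermediate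
14 | 2-[3-(benzyloxy)-2,4,5-trimethoxyphenyl]-5,6,7,8-tetramethoxy-4H-chromen-4-one | COc1cc(-c2cc(=O)c3c(OC)c(OC)c(OC)c(OC)c3o2)c(OC)c(OCc4ccccc4)c1OC | intermediate
15 | Agehoustin C, 2-(3-hydroxy-2,4,5-trimethoxyphenyl)-5,6,7,8-tetramethoxy-4H-chromen-4-one (achiral) | COc1cc(-c2cc(=O)c3c(OC)c(OC)c(OC)c(OC)c3o2)c(OC)c(O)c1OC | target

**Totals and risks**

Total step count: 9.
Longest linear sequence: 6 steps (steps 4 to 9, from 8 to 15); the other branch is 5 steps (steps 1, 2, 3, 8, 9).

Three steps most likely to fail:

Step 8 (the proposed new coupling). The risks are protodecarboxylation of 13 before palladation, a stall at the 2,3-dihydro stage if β-hydride elimination is slow, and competing arylation at C3. The fallback is known chemistry (Baker–Venkataraman flavone synthesis); it sets out from 5, uses 13, and comes back at 14. Acid 13 is esterified with the phenol of 5 (EDC·HCl, DMAP, CH2Cl2, rt) to give 2-acetyl-3,4,5,6-tetramethoxyphenyl 3-(benzyloxy)-2,4,5-trimethoxybenzoate F1. LiN(SiMe3)2 in THF (−20 °C to rt) then triggers the O-to-C acyl shift to 1-[3-(benzyloxy)-2,4,5-trimethoxyphenyl]-3-(2-hydroxy-3,4,5,6-tetramethoxyphenyl)propane-1,3-dione F2. TsOH·H2O in toluene at 80 °C cyclodehydrates it to 14.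

Step 7 (Ullmann methoxylation). The bromide is electron-rich and flanked by a methoxy group, so slow coupling and hydrodebromination are the risks. The fallback makes the C–O bond by boron oxidation and brings in the carboxyl group last; it sets out from 10 and comes back at 13. Dibromide 10 is converted to aryllithium 11 as in step 6, and B(OMe)3 turns it into lithium [3-(benzyloxy)-5-bromo-2,4-dimethoxyphenyl]trimethoxyborate F3. This is oxidised in the same flask (AcOH, 30% H2O2) to 3-(benzyloxy)-5-bromo-2,4-dimethoxyphenol F4. MeI and K2CO3 in DMF give 3-(benzyloxy)-1-bromo-2,4,5-trimethoxybenzene F5. Bromine–lithium exchange (n-BuLi, THF, −78 °C) gives [3-(benzyloxy)-2,4,5-trimethoxyphenyl]lithium F6, which is quenched with CO2 and acidified to 13.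

Step 2 (ortho-acetylation). The position is hindered and BF3·OEt2 can cleave a methyl ether next to the new carbonyl. The fallback builds the acetyl group from an aldehyde; it sets out from 4 and comes back at 5. Magnesium-mediated ortho-formylation (MgCl2, Et3N, paraformaldehyde, MeCN, reflux) gives 2-hydroxy-3,4,5,6-tetramethoxybenzaldehyde F7. MeMgBr (2.2 equiv, THF, 0 °C) gives racemic 2-(1-hydroxyethyl)-3,4,5,6-tetramethoxyphenol F8. MnO2 in CH2Cl2 oxidises the benzylic alcohol to 5, which removes the racemic centre.

**Further compounds**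

F1 | step 8 | 2-acetyl-3,4,5,6-tetramethoxyphenyl 3-(benzyloxy)-2,4,5-trimethoxybenzoate | CC(=O)c1c(OC(=O)c2cc(OC)c(OC)c(OCc3ccccc3)c2OC)c(OC)c(OC)c(OC)c1OC
F2 | step 8 | 1-[3-(benzyloxy)-2,4,5-trimethoxyphenyl]-3-(2-hydroxy-3,4,5,6-tetramethoxyphenyl)propane-1,3-dione | O=C(CC(=O)c1c(O)c(OC)c(OC)c(OC)c1OC)c2cc(OC)c(OC)c(OCc3ccccc3)c2OC
F3 | step 7 | lithium [3-(benzyloxy)-5-bromo-2,4-dimethoxyphenyl]trimethoxyborate | [Li+].CO[B-](OC)(OC)c1cc(Br)c(OC)c(OCc2ccccc2)c1OC
F4 | step 7 | 3-(benzyloxy)-5-bromo-2,4-dimethoxyphenol | Oc1cc(Br)c(OC)c(OCc2ccccc2)c1OC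
F5 | step 7 | 3-(benzyloxy)-1-bromo-2,4,5-trimethoxybenzene | COc1cc(Br)c(OC)c(OCc2ccccc2)c1OC
F6 | step 7 | [3-(benzyloxy)-2,4,5-trimethoxyphenyl]lithium | [Li]c1cc(OC)c(OC)c(OCc2ccccc2)c1OC
F7 | step 2 | 2-hydroxy-3,4,5,6-tetramethoxybenzaldehyde | O=Cc1c(O)c(OC)c(OC)c(OC)c1OC
F8 | step 2 | 2-(1-hydroxyethyl)-3,4,5,6-tetramethoxyphenol (racemate) | CC(O)c1c(O)c(OC)c(OC)c(OC)c1OC
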